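## Structural features

The target 22 is a flavonol: a 4H-chromen-4-one in which benzene ring A and pyranone ring C share the C4a–C8a bond, with the 4-methoxyphenyl ring B joined to C2 by one aryl–vinyl bond. Ring C carries the C4 carbonyl and a free enolic hydroxyl on C3. Ring A carries methoxy groups on C5, C6, C7 and C8; because C8a bears the ring oxygen O1, five neighbouring carbons of ring A are oxygenated and the sixth, C4a, bears the carbonyl carbon. The target has no stereocentre and no stereogenic double bond, so every problem is one of regiochemistry and oxidation level; the stereocentres that appear on the way (in 3, 4, 10, 12, 18, 20) are racemic and are erased. Fragile points are the C5 methoxy group (peri to the C4 carbonyl, easily cleaved by chelating Lewis acids), the electron-rich ring A (open to oxidation to quinones) and the 3-hydroxy enone (metal-chelating, oxidised in base), which is therefore unmasked last. The real difficulty is ring A: a hexasubstituted benzene in which exactly one of five contiguous oxygens (that on C8a) must stay unmethylated and must lie next to the only carbon (C4a) open to acylation. The key step meets this by building the benzene rather than substituting one: C8a, C8, C7 and C6 with their oxygens come from a squarate-derived cyclobutenone, and C4a and C5 come from methoxyethyne. The C8a hydroxyl is thus the former cyclobutenone carbonyl, and C4a is the one unsubstituted position by construction.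

## Logic of the disconnections

22 ⇒ 21. Only the benzyl–oxygen bond on O3 is cut. The 3-oxygen has to pass through ring C formation at the right oxidation level but masked, so that no late C3 oxidation is needed. The forward step must cleave this ether without touching the C2=C3 bond, the C4 carbonyl or five aryl methyl ethers, which points to hydrogenolysis.

21 ⇒ 13 + 18. The cuts are O1–C2 and C4–C4a, so ring C is removed as a three-carbon unit (C2, C3, C4) that already carries ring B and the protected O3. The cut is placed here because 13 has a single free ring carbon, ortho to its hydroxyl, so the site of C-acylation is not a selectivity question. The gain is two fragments of similar size, each a few steps from commercial material. The demand is that the ester carbon of 18 (not its ketone carbon) bonds to C4a, which calls for thermal, acid-free conditions.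

18 ⇒ 14 + 15. The cut is the future C2–C3 bond, between the α-carbon of 14 and the acyl carbon of 15 (Claisen retron). Both pieces are commercial and the benzyl ether is already in place. The forward step must give C- and not O-acylation and must not lose enolate to the more acidic product.

13 ⇒ 4 + 8. The cuts are C8a–C4a and C5–C6; the C8–C8a bond, present in 4, is broken and re-formed in the course of the reaction. This splits the pentaoxygenated ring into a four-carbon unit with four oxygens and a two-carbon unit with one, so no aromatic substitution and no differentiation of five oxygens is required. The demand is that the vinylketene from 4 is intercepted by 8 with the CH carbon of 8 bonding to the ketene carbon, and that the methoxy group on the sp3 carbon turns outward in both ring openings.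

4 ⇒ 3 ⇒ 1. The cuts are the O–CH3 bond on the sp3 carbon and then the C–H bond on the same carbon. 1 already holds the four ring carbons and all four oxygens. The demands are a single 1,2-hydride addition and an O-methylation mild enough for a strained hydroxy ketone that loses methanol in acid and opens in strong base. The oxygen is carried as its methyl ether because it is the C8 methoxy of 22, and because a free hydroxyl would let the vinylketene close to a furanone.

8 ⇒ 5. No skeletal bond is cut; the triple bond is traced back to one C–OMe and one C–Cl bond removed by two eliminations. The demand is excess amide base and isolation of a low-boiling, polymerisable product as a cold solution.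

## Other disconnections considered

Alternative 1: The cut passes through ring C at O1–C2 and C3–C4 and leaves salicylaldehyde A1 (2-hydroxy-3,4,5,6-tetramethoxybenzaldehyde) and nitroalkene A2 ((E)-1-methoxy-4-(2-nitroethenyl)benzene). In the forward sense DABCO would trigger oxa-Michael addition of the phenol of A1 to A2, the nitronate would add to the aldehyde (Henry step) and water would be lost, giving racemic nitrochromene A3 (5,6,7,8-tetramethoxy-2-(4-methoxyphenyl)-3-nitro-2H-chromene).
- In favour: two ring C bonds form in one base-catalysed operation near room temperature, no protecting group is needed, and the nitro group marks C3 for later oxygenation.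
- Against: ring A is not addressed, since A1 already holds the five contiguous oxygens and would itself come from 13 by ortho-formylation. The formyl group of A1 lies between a hydroxyl and a methoxy group on a very electron-rich ring and is a poor electrophile for the Henry closure. A3 is at the wrong oxidation level (C4 is CH, C3 bears nitrogen, C2 is a stereocentre that must be flattened again), so epoxidation of the nitroalkene, loss of nitrite and dehydrogenation would still be needed on an oxidation-prone arene.
- Comparison: on mechanism its ring C closure is the better one, far milder than the 250 °C condensation of step 6. On structure it is weaker, because it needs 13, and hence the chosen key step or an equivalent, in any case. On step economy it is longer, about five operations from 13 to 22 against two.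

Alternative 2: The cut is made in ring A at C4a–C5 and C8–C8a. Pyranone A4 (3-(benzyloxy)-2-(4-methoxyphenyl)-4H-pyran-4-one), metalated at C5, would add to one carbonyl of 1 to give racemic adduct A5 (3-(benzyloxy)-5-(1-hydroxy-2,3-dimethoxy-4-oxocyclobut-2-en-1-yl)-2-(4-methoxyphenyl)-4H-pyran-4-one). Heating A5 in xylene should open the four-membered ring to a dienylketene, which closes onto C6 of the pyranone by six-electron electrocyclisation and tautomerises to hydroquinone A6 (3-(benzyloxy)-5,8-dihydroxy-6,7-dimethoxy-2-(4-methoxyphenyl)-4H-chromen-4-one).
- In favour: thermal ring expansion of 4-aryl- and 4-alkenyl-4-hydroxycyclobutenones from squarates is an established reaction class and the closure is intramolecular. Rings B and C and the protected O3 are in place before ring A is built, and the conditions are neutral.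
- Against: A6 has free hydroxyls on C5 and C8, a para-hydroquinone that oxidises readily to the quinone and needs a double O-methylation (to reach 21); the C5 hydroxyl is hydrogen-bonded to the C4 carbonyl and alkylates slowly. A4 needs a synthesis of its own, and its metalation at C5 rather than C6, next to its own electrophilic enone, is uncertain.
- Comparison: on mechanism and precedent it is the better plan for the ring-forming event. It is equal in relying on cyclobutenone opening and six-electron closure, and equal in convergence. On structure it is weaker: only the C6 and C7 methoxy groups arrive as such, whereas the chosen step delivers all four methoxy groups and the one free hydroxyl in the right place. On step economy it is longer once the route to A4 and the methylation are counted.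

Alternative 3: The cut takes C8a–O1, C4a–C4 and O1–C2. Aryne A8 (3,4,5,6-tetramethoxybenzyne), released by CsF from silyl triflate A7 (2,3,4,5-tetramethoxy-6-(trimethylsilyl)phenyl trifluoromethanesulfonate), would be attacked by the carboxylate of acid A9 (3-(4-methoxyphenyl)prop-2-ynoic acid). The aryl anion so formed would attack the carboxyl carbon, which amounts to insertion of A8 into the C–O bond of A9, and the freed phenoxide would close ring C by conjugate addition to the alkynyl ketone, giving flavone A10 (5,6,7,8-tetramethoxy-2-(4-methoxyphenyl)-4H-chromen-4-one).
- In favour: A8 is symmetrical, so the insertion has no regiochemical question. The cascade is ionic, fluoride-triggered and mild, belongs to a known reaction class, and forms three bonds in one flask.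
- Against: A10 lacks the C3 hydroxyl, so a late oxidation of C3 on an electron-rich flavone is added. A7 is itself a hexasubstituted benzene that would be made from a phenol such as 13 by ortho-bromination, O-silylation, retro-Brook shift and triflation, so the pentaoxygenated ring must already exist. Simple O-arylation of A9 by protonation of the aryl anion competes with the acyl shift.
- Comparison: on mechanism and precedent of the key event it is the better plan, and it is equal in convergence. On structure it is weaker because it takes ring A as given. On step economy it is longer: about three steps from 13 to A7, the insertion, then C3 hydroxylation.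

Key step: step 4

Remark: the atom mapping of the benzannulation was rechecked and needs no correction (cyclobutenone C1, C2, C3, C4 become C8a, C6, C7, C8; the CH and C–OMe carbons of the alkyne become C4a and C5). By CIP rules the enol ether double bonds of 9, 10 and 11 are Z although the methoxy group turns outward. 8 is assumed to be handled only as a cold, freshly distilled toluene solution.

## Route

Step 1
Reactants: 1 dimethyl squarate (3,4-dimethoxycyclobut-3-ene-1,2-dione)
Product: 3 racemic 4-hydroxy-2,3-dimethoxycyclobut-2-en-1-one, via aluminate alkoxide 2 (not isolated)
Conditions: LiAlH(OtBu)3 (1.05 equiv), THF, −78 → −40 °C; cold aq KNaC4H4O6, pH 7; used crude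
Reagents that add atoms: none
Why: Monoreduction of a squarate ester: the bulky, weak alkoxyaluminium hydride adds 1,2 to one of the two equivalent carbonyls and aluminate 2 resists a second addition at low temperature; neutral work-up avoids acid-induced loss of methanol. The new stereocentre is racemic and is erased in step 4.

Step 2
Reactants: 3 racemic 4-hydroxy-2,3-dimethoxycyclobut-2-en-1-one
Product: 4 racemic 2,3,4-trimethoxycyclobut-2-en-1-one
Conditions: MeI (5 equiv), Ag2O (1.5 equiv), MeCN, 4 Å sieves, rt, dark
Reagents that add atoms: iodomethane, CI
Why: Purdie methylation: Ag2O activates MeI and takes up HI without forming a free alkoxide, so the strained hydroxy ketone should be etherified without base-induced ring opening; the stereocentre is untouched and stays racemic.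

Step 3
Reactants: 5 chloroacetaldehyde dimethyl acetal (2-chloro-1,1-dimethoxyethane)
Product: 8 methoxyethyne, via 1-chloro-2-methoxyethene 6 (not isolated), via sodium methoxyethynide 7 (not isolated)
Conditions: NaNH2 (3.2 equiv), liq. NH3, −35 °C; NH3 evaporated; cold sat. aq NaCl, −70 → 40 °C, distilled into toluene at −78 °C
Reagents that add atoms: none
Why: Double elimination (methanol, then HCl) with NaNH2 in liquid ammonia, the standard route to 1-alkoxyalkynes; the third equivalent of base holds the product as the non-volatile acetylide 7 until the aqueous quench, after which low-boiling 8 distils straight into cold toluene.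

Step 4
Reactants: 4 racemic 2,3,4-trimethoxycyclobut-2-en-1-one; 8 methoxyethyne
Product: 13 2,3,4,5-tetramethoxyphenol, via vinylketene 9 (not isolated), via vinylcyclobutenone 10 (not isolated), via dienylketene 11 (not isolated), via cyclohexadienone 12 (not isolated)
Conditions: 8 (4 equiv, toluene solution), sealed tube, Ar, 80 → 110 °C; then K2CO3, MeOH, rt, Ar
Reagents that add atoms: none
Why: Proposed new method: thermal four-electron conrotatory opening of 4, with the methoxy group on the sp3 carbon turning outward, should give vinylketene 9, whose ketene C=C adds across 8 in a regioselective [2+2] cycloaddition in which the nucleophilic CH terminus of the ynol ether bonds to the electrophilic ketene carbon (future C8a–C4a) and the methoxy-bearing alkyne carbon to the ketene α-carbon (future C5–C6), giving 10. A second four-electron opening of 10 should give dienylketene 11, which closes ring A by thermal disrotatory six-electron electrocyclisation (re-forming the C8–C8a bond) to 12, and enolisation then delivers 13. The closest known reaction type is the Danheiser benzannulation of alkyl- and aryl-substituted cyclobutenones with alkoxy- or siloxyalkynes to 3-alkoxyphenols; the new element is a 2,3,4-trialkoxycyclobutenone as vinylketene source, whose α-methoxy ketene is a weaker electrophile. No stereocentre is created and that of 4 is lost in the first ring opening. The step needs regiocontrol in the [2+2] event, secured by the strong polarisation of the ynol ether (largest HOMO coefficient on the unsubstituted carbon) matched with the ketene LUMO on the carbonyl carbon, and it needs the dienyl arm of 10 to turn inward, secured by the preference of an oxygen donor on the sp3 carbon of a cyclobutenone for outward rotation. Because C6, C7 and C8 all carry methoxy groups, even a direct [4+2] capture of 9 by 8 with the same polarity would lead to the same constitution 13. An excess of 8, which has no β-hydrogen and so cannot fragment by retro-ene loss of an alkene, is used to outrun ketene dimerisation, and the carbonate methanolysis returns any 13 that was acylated on oxygen by 9.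

Step 5
Reactants: 14 ethyl benzyloxyacetate; 15 4-methoxybenzoyl chloride
Product: 18 racemic ethyl 2-(benzyloxy)-3-(4-methoxyphenyl)-3-oxopropanoate, via lithium enolate 16 (not isolated), via ketoester enolate 17 (not isolated)
Conditions: 14 (2 equiv), LiN(SiMe3)2 (2 equiv), THF, −78 °C; 15 (1 equiv), −78 → 0 °C; 1 M HCl
Reagents that add atoms: none
Why: Crossed Claisen condensation: the lithium ester enolate 16 is C-acylated by the aroyl chloride, and the second equivalent of 16 deprotonates the more acidic product to 17, which protects it from a second acylation until the acid quench. The new stereocentre is racemic and disappears in step 6.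

Step 6
Reactants: 13 2,3,4,5-tetramethoxyphenol; 18 racemic ethyl 2-(benzyloxy)-3-(4-methoxyphenyl)-3-oxopropanoate
Product: 21 3-(benzyloxy)-5,6,7,8-tetramethoxy-2-(4-methoxyphenyl)-4H-chromen-4-one, via aroylketene 19 (not isolated), via diketone 20 (not isolated)
Conditions: 18 (1.5 equiv), Ph2O, 240–250 °C, Ar, EtOH distilled off
Reagents that add atoms: none
Why: Mentzer-type thermal chromone synthesis: 18 should lose ethanol to aroylketene 19, which acylates the only free ring carbon of 13 (ortho to the hydroxyl, activated by ortho and para oxygen donors) to give 20; the phenolic oxygen then adds to the aroyl carbonyl and water is lost, closing ring C with the aryl group on C2. Acid-free conditions avoid closure in the Pechmann sense to a 4-arylcoumarin, and reversible capture of 19 on the phenolic oxygen does not drain material at this temperature.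

Step 7
Reactants: 21 3-(benzyloxy)-5,6,7,8-tetramethoxy-2-(4-methoxyphenyl)-4H-chromen-4-one
Product: 22 3-hydroxy-5,6,7,8-tetramethoxy-2-(4-methoxyphenyl)-4H-chromen-4-one
Conditions: H2 (1 atm), Pd/C (10 wt% palladium metal on carbon), EtOAc–MeOH, rt
Reagents that add atoms: none
Why: Hydrogenolysis of a benzyl ether; the C2=C3 bond belongs to the cross-conjugated pyranone and should not be reduced under these mild conditions, and the aryl methyl ethers are inert.

## Compound list

1 | dimethyl squarate (3,4-dimethoxycyclobut-3-ene-1,2-dione) | COC1=C(OC)C(=O)C1=O | starting material
2 | lithium tri-tert-butoxy[(2,3-dimethoxy-4-oxocyclobut-2-en-1-yl)oxy]aluminate, racemic | [Li+].COC1=C(OC)C(O[Al-](OC(C)(C)C)(OC(C)(C)C)OC(C)(C)C)C1=O | intermediate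
3 | 4-hydroxy-2,3-dimethoxycyclobut-2-en-1-one, racemic | COC1=C(OC)C(O)C1=O | intermediate
4 | 2,3,4-trimethoxycyclobut-2-en-1-one, racemic | COC1C(=O)C(OC)=C1OC | intermediate
5 | chloroacetaldehyde dimethyl acetal (2-chloro-1,1-dimethoxyethane) | COC(CCl)OC | starting material
6 | 1-chloro-2-methoxyethene, E/Z mixture of no consequence | COC=CCl | intermediate
7 | sodium methoxyethynide | [Na+].[C-]#COC | intermediate
8 | methoxyethyne | COC#C | intermediate
9 | (3Z)-2,3,4-trimethoxybuta-1,3-dien-1-one | CO/C=C(OC)/C(OC)=C=O | intermediate
10 | 4-[(Z)-1,2-dimethoxyethenyl]-3,4-dimethoxycyclobut-2-en-1-one, racemic | CO/C=C(OC)/C1(OC)C(OC)=CC1=O | intermediate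
11 | (3Z,5Z)-3,4,5,6-tetramethoxyhexa-1,3,5-trien-1-one | O=C=C/C(OC)=C(OC)\C(OC)=C\OC | intermediate
12 | 3,4,5,6-tetramethoxycyclohexa-2,4-dien-1-one, racemic | COC1C(=O)C=C(OC)C(OC)=C1OC | intermediate
13 | 2,3,4,5-tetramethoxyphenol | COc1cc(O)c(OC)c(OC)c1OC | intermediate
14 | ethyl benzyloxyacetate | CCOC(=O)COCc1ccccc1 | starting material
15 | 4-methoxybenzoyl chloride | COc1ccc(C(Cl)=O)cc1 | starting material
16 | lithium 2-(benzyloxy)-1-ethoxyethen-1-olate, geometry immaterial | [Li+].CCOC([O-])=COCc1ccccc1 | intermediate
17 | lithium enolate of ethyl 2-(benzyloxy)-3-(4-methoxyphenyl)-3-oxopropanoate | [Li+].CCOC(=O)[C-](OCc1ccccc1)C(=O)c1ccc(OC)cc1 | intermediate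
18 | ethyl 2-(benzyloxy)-3-(4-methoxyphenyl)-3-oxopropanoate, racemic | CCOC(=O)C(OCc1ccccc1)C(=O)c1ccc(OC)cc1 | intermediate
19 | 2-(benzyloxy)-3-(4-methoxyphenyl)-3-oxoprop-1-en-1-one (aroylketene) | O=C=C(OCc1ccccc1)C(=O)c1ccc(OC)cc1 | intermediate
20 | 2-(benzyloxy)-1-(2-hydroxy-3,4,5,6-tetramethoxyphenyl)-3-(4-methoxyphenyl)propane-1,3-dione, racemic | COc1ccc(C(=O)C(OCc2ccccc2)C(=O)c2c(O)c(OC)c(OC)c(OC)c2OC)cc1 | intermediate
21 | 3-(benzyloxy)-5,6,7,8-tetramethoxy-2-(4-methoxyphenyl)-4H-chromen-4-one | COc1ccc(-c2oc3c(OC)c(OC)c(OC)c(OC)c3c(=O)c2OCc2ccccc2)cc1 | intermediate
22 | 3-hydroxy-5,6,7,8-tetramethoxy-2-(4-methoxyphenyl)-4H-chromen-4-one | COc1ccc(-c2oc3c(OC)c(OC)c(OC)c(OC)c3c(=O)c2O)cc1 | target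

## Step count and least certain steps

Total step count: 7. Longest linear sequence: 5 steps (steps 1, 2, 4, 6, 7, from 1 to 22); steps 3 and 5 are one-step side branches that join at steps 4 and 6.

Step 4 (key step, proposed new method). The vinylketene 9 may reclose or dimerise faster than it is intercepted, while 8 is lost by thermal oligomerisation. Both partners are donor-substituted, so the ketene–alkyne union lacks the strong electrophile–nucleophile match of the known cases. Fallback by known chemistry, setting out from 1 and coming back to the route at 13:
- Methyl vinyl ether is lithiated with t-BuLi in THF to (1-methoxyethenyl)lithium F1, which is added to 1 at −78 °C to give lithium 2,3-dimethoxy-1-(1-methoxyethenyl)-4-oxocyclobut-2-en-1-olate F2.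
- Methyl triflate added to the same flask gives racemic 2,3,4-trimethoxy-4-(1-methoxyethenyl)cyclobut-2-en-1-one F3.
- Heating F3 in toluene at 110 °C should open the ring, methoxy outward, to (3Z)-2,3,4,5-tetramethoxyhexa-1,3,5-trien-1-one F4, which closes by six-electron electrocyclisation to 2,3,4,5-tetramethoxycyclohexa-2,4-dien-1-one F5 and tautomerises to 13.

This is the established thermal ring expansion of squarate-derived 4-alkenyl-4-alkoxycyclobutenones. It replaces an intermolecular ketene–alkyne union by an intramolecular closure, needs neither 4 nor 8, and would take two operations from 1 to 13 instead of four.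

Step 6. C-acylation at the crowded ortho carbon may be slower than thermal breakdown of the ketoester by ketene dimerisation or decarboxylative pathways, and any adventitious acid would steer closure towards the isomeric coumarin. The phenol carries a single hydroxyl and is less reactive than the polyphenols for which this condensation works best. Fallback, setting out from 13 and coming back at 22:
- Acetylation of the free ortho carbon (AcOH, BF3·OEt2, 70 °C; Friedel–Crafts/Fries type) gives 1-(2-hydroxy-3,4,5,6-tetramethoxyphenyl)ethan-1-one F6.
- Claisen–Schmidt condensation with 4-methoxybenzaldehyde (KOH, EtOH) gives (E)-1-(2-hydroxy-3,4,5,6-tetramethoxyphenyl)-3-(4-methoxyphenyl)prop-2-en-1-one F7.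
- Oxidative cyclisation with catalytic I2 in DMSO at 120 °C gives 5,6,7,8-tetramethoxy-2-(4-methoxyphenyl)-4H-chromen-4-one F8.
- Epoxidation of the C2=C3 bond with dimethyldioxirane gives the racemic 2,3-epoxy-5,6,7,8-tetramethoxy-2-(4-methoxyphenyl)-2,3-dihydro-4H-chromen-4-one F9, which should isomerise with catalytic TsOH to 22.

An Algar–Flynn–Oyamada closure of F7 is avoided because chalcones with a methoxy group at the second ortho position tend to close to aurones. The detour is four steps instead of two and needs neither 18 nor 21.

Step 2. The alcohol may be consumed by ring opening or by loss of methanol before O-alkylation is complete, because the strained α-hydroxy ketone tolerates neither base nor acid well; slow oxidation by Ag2O is also conceivable. Fallback, setting out from 1 and coming back at 4 without passing through 3: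
- Ketalisation of one carbonyl of 1 with MeOSiMe3 and catalytic Me3SiOTf in CH2Cl2 should give 2,3,4,4-tetramethoxycyclobut-2-en-1-one F10.
- Ionic hydrogenation (Et3SiH, catalytic Me3SiOTf, CH2Cl2, −78 °C) then replaces one ketal methoxy group by hydrogen.

Ionisation of F10 gives a trimethoxycyclobutenyl cation that is symmetrical about the axis through the carbonyl carbon and the central methoxy carbon, so hydride capture at either terminus gives the same compound 4. The free alcohol and every basic reagent are avoided; over-reduction has to be held back by stoichiometry and low temperature.

## Further compounds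

F1 | step 4 | (1-methoxyethenyl)lithium | [Li]C(=C)OC
F2 | step 4 | lithium 2,3-dimethoxy-1-(1-methoxyethenyl)-4-oxocyclobut-2-en-1-olate, racemic | [Li+].COC(=C)C1([O-])C(OC)=C(OC)C1=O
F3 | step 4 | 2,3,4-trimethoxy-4-(1-methoxyethenyl)cyclobut-2-en-1-one, racemic | COC(=C)C1(OC)C(OC)=C(OC)C1=O
F4 | step 4 | (3Z)-2,3,4,5-tetramethoxyhexa-1,3,5-trien-1-one | C=C(OC)/C(OC)=C(OC)\C(OC)=C=O
F5 | step 4 | 2,3,4,5-tetramethoxycyclohexa-2,4-dien-1-one | COC1=C(OC)C(OC)=C(OC)C(=O)C1
F6 | step 6 | 1-(2-hydroxy-3,4,5,6-tetramethoxyphenyl)ethan-1-one | COc1c(O)c(C(C)=O)c(OC)c(OC)c1OC
F7 | step 6 | (E)-1-(2-hydroxy-3,4,5,6-tetramethoxyphenyl)-3-(4-methoxyphenyl)prop-2-en-1-one | COc1ccc(/C=C/C(=O)c2c(O)c(OC)c(OC)c(OC)c2OC)cc1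
F8 | step 6 | 5,6,7,8-tetramethoxy-2-(4-methoxyphenyl)-4H-chromen-4-one | COc1ccc(-c2cc(=O)c3c(OC)c(OC)c(OC)c(OC)c3o2)cc1
F9 | step 6 | 2,3-epoxy-5,6,7,8-tetramethoxy-2-(4-methoxyphenyl)-2,3-dihydro-4H-chromen-4-one, racemic, epoxide necessarily cis-fused | COc1ccc(C23OC2C(=O)c2c(OC)c(OC)c(OC)c(OC)c2O3)cc1
F10 | step 2 | 2,3,4,4-tetramethoxycyclobut-2-en-1-one | COC1=C(OC)C(OC)(OC)C1=O
A1 | alternative 1 | 2-hydroxy-3,4,5,6-tetramethoxybenzaldehyde | COc1c(O)c(C=O)c(OC)c(OC)c1OC
A2 | alternative 1 | (E)-1-methoxy-4-(2-nitroethenyl)benzene | COc1ccc(/C=C/[N+](=O)[O-])cc1
A3 | alternative 1 | 5,6,7,8-tetramethoxy-2-(4-methoxyphenyl)-3-nitro-2H-chromene, racemic | COc1ccc(C2Oc3c(OC)c(OC)c(OC)c(OC)c3C=C2[N+](=O)[O-])cc1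
A4 | alternative 2 | 3-(benzyloxy)-2-(4-methoxyphenyl)-4H-pyran-4-one | COc1ccc(-c2occc(=O)c2OCc2ccccc2)cc1
A5 | alternative 2 | 3-(benzyloxy)-5-(1-hydroxy-2,3-dimethoxy-4-oxocyclobut-2-en-1-yl)-2-(4-methoxyphenyl)-4H-pyran-4-one, racemic | COC1=C(OC)C(O)(c2coc(-c3ccc(OC)cc3)c(OCc3ccccc3)c2=O)C1=O
A6 | alternative 2 | 3-(benzyloxy)-5,8-dihydroxy-6,7-dimethoxy-2-(4-methoxyphenyl)-4H-chromen-4-one | COc1ccc(-c2oc3c(O)c(OC)c(OC)c(O)c3c(=O)c2OCc2ccccc2)cc1
A7 | alternative 3 | 2,3,4,5-tetramethoxy-6-(trimethylsilyl)phenyl trifluoromethanesulfonate | COc1c(OC)c(OC)c(OC)c([Si](C)(C)C)c1OS(=O)(=O)C(F)(F)F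
A8 | alternative 3 | 3,4,5,6-tetramethoxybenzyne (1,2-didehydro-3,4,5,6-tetramethoxybenzene) | COC1=C(OC)C(OC)=C(OC)C#C1
A9 | alternative 3 | 3-(4-methoxyphenyl)prop-2-ynoic acid | COc1ccc(C#CC(=O)O)cc1
A10 | alternative 3 | 5,6,7,8-tetramethoxy-2-(4-methoxyphenyl)-4H-chromen-4-one | COc1ccc(-c2cc(=O)c3c(OC)c(OC)c(OC)c(OC)c3o2)cc1
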